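Dawn and spring are two closed, stirred flasks of solid substrate and reagent, which you read at 5.0 h. Four earlier runs show how the curves go.

| setting | theta | eta | alpha | epsilon | spring | dawn |
|---|---|---|---|---|---|---|
| solid substrate | 0.44 M | 0.73 M | 1.1 M | 0.50 M | 1.0 M | 0.50 M |
| reagent | 0.30 M | 0.30 M | 0.30 M | 0.59 M | 0.600 M | 0.300 M |
| remark | run made earlier | run made earlier | run made earlier | run made earlier |  |  |
| time |  |  |  |  | 5.0 h | 5.0 h |

- theta (time / h: product / %, solid substrate / %): 1.00: 1, 90; 2.00: 9, 80; 3.00: 15, 65; 4.00: 24, 52; 5.00: 34, 44
- eta (time / h: product / %, solid substrate / %): 0.417: 0, 95; 0.833: 3, 93; 1.33: 2, 91; 2.50: 9, 82; 5.00: 21, 66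
- alpha (time / h: product / %, solid substrate / %): 1.00: 2, 95; 2.00: 3, 93; 3.00: 8, 88; 4.00: 7, 82; 5.00: 12, 77
- epsilon (time / h: product / %, solid substrate / %): 1.00: 2, 90; 2.00: 13, 80; 3.00: 23, 73; 4.00: 38, 59; 5.00: 42, 49

(scatter of a reading: 2 percentage points)

- solid, in amounts per volume of the solution: solid substrate
- at the start none of the solid substrate is in solution
- what has only dissolved of solid substrate counts as not reacted

- which of the two ends with the higher amount of product, in percent of the solid substrate charged ("neither" if they lie within 2 percentage points) (spring / dawn / neither)
- product at the end, in percent of the solid substrate charged, spring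
- product at the end, in percent of the solid substrate charged, dawn

Draw the solid line first. By the last reading, theta has lost 0.246 M from a charge of 0.44 M, and alpha has lost 0.253 M from 1.1 M. The readings fall about straight, which reads as an apparent zero order. Averaged over the four runs, the feed F, the solid lost per hour, reads 0.0501 M h⁻¹.

Now count turnovers. One turnover, τ, is the charge divided by F, and it marks the knee where the straight line meets zero. For dawn τ is 9.97 h and for spring 19.9 h. So at the reading dawn has done half a turnover and spring a quarter, and both reckoned knees lie later than 5.0 h.

Theta's product curve starts flat, with a reading of 1% after 1.00 h. From 2.00 h to 5.00 h theta's product then climbs at a read 0.0367 M h⁻¹, slower than F. Theta's last reading is 0.150 M of product and epsilon's, with about twice the reagent and a somewhat larger solid charge, is 0.210 M. Theta's reagent matches dawn's and epsilon's nearly matches spring's, so, carrying these molar amounts over to the new charges, I reckon 29.9% of the charge for dawn and 21.0% for spring.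

The forecast names dawn, with 21% for spring and 30% for dawn, on the ground that “Neither new run exhausts its solid”.

The flasks end at 19.2% for spring and 28.6% for dawn, so dawn ends higher.

    starting material → intermediate A (k = 0.00317 s⁻¹)
    reagent + intermediate A → product (k = 5.93 × 10⁻⁴ L mol⁻¹ s⁻¹)
    solid substrate ⇌ starting material, rate k3*(cs3 - [starting material]) while solid is left; crystals form when [starting material] > cs3 (solubility = 0.210 M, k = 6.85 × 10⁻⁵ s⁻¹)
    starting material + reagent ⇌ intermediate B (K = 4.90 L mol⁻¹, k = 1.98 × 10⁻⁴ L mol⁻¹ s⁻¹)

With F, dawn's solid substrate reckons to 49.9% at the reading, and the flask holds 49.3%. Spring reckons to 74.9% and holds 74.6%. Now take spring's neighbour, the same flask with 0.15 M of reagent. The same feed and the same charge again give 74.9%, and that flask holds 74.6%. Its product, however, reaches 8.89%, with intermediate A at 15.9% and 40% of its reagent charge left unbound.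

(The readings come from a simulation for substances that don't exist; noise was put on by code.)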